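The runs were generated by integration with made-up constants; noise was put on by code.

Take the charge of Z as the unit of catalyst. Z turns E into J, and the question is what part of that unit still works once D, charged beside it, has acted.

all flasks: E 0.050 M
- elm: Z 5 µM; D 0.46 µM; run made earlier
- oak: Z 5 µM; D 0.69 µM; run made earlier
- flask: Z 5.0 µM; D 0.92 µM

| run | time / s | J / % | E / % |
|---|---|---|---|
| elm | 15.0 | 65.9 | 33.8 |
| elm | 40.0 | 89.8 | 10.1 |
| elm | 80.0 | 96.8 | 3.5 |
| elm | 120 | 98.2 | 1.3 |
| oak | 15.0 | 64.7 | 35.7 |
| oak | 40.0 | 88.8 | 11.3 |
| oak | 80.0 | 96.6 | 3.4 |
| oak | 120 | 98.1 | 2.0 |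

(scatter of a reading: 0.3 percentage points)

1. factor on the rate of making J when 20% of the E are converted if Z is charged twice over
2. factor on the rate when 20% of the E are converted if Z is charged at 25 µM instead

- no earlier run changes the charge of Z; that part of a forecast is a guess

Two people dispute this. The bystander holds that the rate follows the charge of Z and that D does not count, so doubling gives 2 and 25 µM gives 5.00. He points out that at 80.0 s elm holds 3.5% of its E and oak 3.4%, a difference inside the scatter of 0.3 percentage points.

The counter writes the balance of the smaller charge. In the flask D is 0.184 of a unit, less than the Z, so if each D takes one Z, D is the limiting reagent of that capture. That leaves w = 0.816, the working share: the part of the charge of Z left free once D has taken its partners. Elm has w of 0.908 and oak 0.862, so oak should keep 0.949 of elm's pace. At 40.0 s the readings of E left are 10.1% in elm and 11.3% in oak, a gap of 1.2 points, which is larger than the scatter of 0.3 points, so at that time oak reads behind elm.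

Doubling Z with D unchanged adds a whole unit on top of w, so my own reckoning for the flask is one plus w, over w: 2.23. The views draw together as D shrinks beside Z, and that is the bystander's region: with elm's D the count gives 2.10 against his 2.

The forecast takes the counter's side, “D removing Z one-for-one with rate proportional to free Z”, and gives 2.2 (1.7 to 2.4) and 5.8 (3.3 to 6.6).

The flask gives a factor of 2.23 for the doubled charge of Z and 5.90 for 25 µM.

    E + Z → J + Z, rate k1*[E]^1.5*[Z]/(1 + ([E]/Kh1)^1.5) (0.0765 M, k = 1.17 × 10⁵ M⁻¹·⁵ s⁻¹)
    Z + D → L (k = 1.46 × 10⁷ M⁻¹ s⁻¹)

At 0.200 min the flask holds 81.6% of its catalyst as Z and 18.4% as L, the form that Z and D make, with D at 0% of its own charge. For 25 µM of Z beside the flask's D, the charge is 5.00 units, and taking away the 0.184 that D holds leaves 4.82 working units, which over w is a factor of 5.90.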